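How high can the excess of right-handed substrate over left-handed substrate climb in this flask by 4.0 d? I follow a single rate, that of the difference between the two, counted as a fraction of both substrates charged together.

| flask | left-handed substrate | right-handed substrate | partner | free catalyst | remark | time |
|---|---|---|---|---|---|---|
| ash | 0.10 M | 0.10 M | 0.80 equiv (fed, over 50 h) | 1 mol% | run made earlier |  |
| oak | 0.10 M | 0.10 M | 0.80 equiv (fed, over 50 h) | 1.5 mol% | run made earlier |  |
| birch | 0.10 M | 0.10 M | 1.2 equiv (fed, over 50 h) | 2 mol% | run made earlier |  |
| flask | 0.10 M | 0.10 M | 0.800 equiv (fed, over 50 h) | 2 mol% |  | 4.0 d |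

| run | time / d | right-handed substrate / % | left-handed substrate / % |
|---|---|---|---|
| ash | 0.208 | 50.2 | 47.7 |
| ash | 0.333 | 49.9 | 44.5 |
| ash | 0.625 | 49.4 | 40.5 |
| ash | 1.25 | 49.0 | 30.7 |
| ash | 2.50 | 43.5 | 18.9 |
| oak | 0.208 | 49.8 | 46.7 |
| oak | 0.333 | 49.9 | 44.5 |
| oak | 0.625 | 49.0 | 40.9 |
| oak | 1.25 | 48.7 | 29.9 |
| oak | 2.50 | 43.1 | 18.7 |
| birch | 0.500 | 49.7 | 37.9 |
| birch | 1.04 | 46.8 | 24.2 |
| birch | 1.25 | 46.2 | 19.3 |
| birch | 2.08 | 42.2 | 5.3 |
| birch | 2.50 | 39.3 | 5.4 |

(standard deviation of a reading: 0.5 percentage points)

* whether the excess of right-handed substrate over left-handed substrate among what is left of the two reaches 99% by 4.0 d (yes / no)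
* the highest excess of right-handed substrate over left-handed substrate among what is left of the two up to 4.0 d

- free catalyst is single-handed; left-handed substrate and right-handed substrate are mirror images of each other, charged as a racemate, each of them at the stated concentration

I treat the partner as the limiting reagent and take each partner to remove one left-handed substrate, so the difference starts growing at the feed rate, 0.192 d⁻¹. Two things slow it. First, some partner may do no work: oak, which has this flask's partner charge at a lower loading of free catalyst, has consumed 38.2% of the two substrates by 2.50 d, a factor 0.955 on what the feed offers.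

Second comes racemization. Between 0.625 d and 2.50 d, oak's right-handed substrate falls by 5.9 percentage points. I charge this to a leak proportional to the difference, and the area under oak's difference over those readings gives 0.167 d⁻¹. Each conversion takes one from one side and adds one to the other, so the difference drains at 0.333 d⁻¹. This gives the quantity I carry, the half-life of the difference under racemization, 2.08 d.

Over the 50 h feed this drain builds up, and the accumulated slowing keeps a factor 0.721 of the consumed amount as difference. Dividing by what remains of the two substrates, I reckon a top of 44.6% at the end of the feed, less than 99%, with decay expected afterwards.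

The forecast answers no, with a top of 40.5% between 37% and 45%: “It will not reach 99%.”

The flask gives no and a top of 43.8%.

    free catalyst + left-handed substrate ⇌ catalyst intermediate A (K = 48.0 L mol⁻¹, k = 42.0 L mol⁻¹ min⁻¹)
    free catalyst + right-handed substrate ⇌ catalyst intermediate B (K = 7.20 L mol⁻¹, k = 3.80 L mol⁻¹ min⁻¹)
    partner + catalyst intermediate A → free catalyst + left-handed product (k = 13.0 L mol⁻¹ min⁻¹)
    partner + catalyst intermediate B → free catalyst + right-handed product (k = 1.20 L mol⁻¹ min⁻¹)
    left-handed substrate ⇌ right-handed substrate (k = 9.80 × 10⁻⁵ min⁻¹)
    partner → decomposed reagent (k = 9.20 × 10⁻⁴ min⁻¹)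

With the partner at 0% of its charge by 4.00 d, the carried half-life of 2.08 d takes the flask's difference from 27 points at 2.08 d to 14 points at 4.00 d, and the flask stands at 16 points. Starting from that value, the same half-life gives 2.2 points for the neighbour read at 10 d, which holds 32.2% right-handed substrate against 29.2% left-handed substrate, a difference of 3 points.

The earlier runs and the new flask are simulated with constants of no real substance; the scatter is artificial.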